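**Strategy.** The 1,2-dioxolane is not constructed in the route: its ring carbons C3, C4 and C5 (C1 = carboxyl carbon), the O–O unit and both ring methyls are the hydrogen peroxide adduct of pentane-2,4-dione. The target is cut at the two flanking bonds C2–C3 and C5–C6, whose CH2 arms lie on opposite ring faces and give the core near twofold symmetry. The precursor is therefore the bis(peroxyketal) 3,5-dimethoxy-3,5-dimethyl-1,2-dioxolane. In one flask, two peroxycarbenium substitutions attach the acetate arm (silyl ketene acetal) and then, through the terminal carbon of a siloxydiene, a C6–C9 enal arm trans to it. Enzymatic reduction sets C7; two olefinations complete the chain.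

Key step: step 4

Remarks: carbon numbers C1–C17 follow the acid chain of the target (C1 = carboxyl carbon, C17 = phenyl-bearing carbon). Compounds 7 and 8 are racemic, and 8 is drawn as the enantiomer that leads to the target. Peroxides 2 and 3 have a high active-oxygen content and are to be handled in solution, on small scale, behind a shield.

Step 1
Reactants: 1 pentane-2,4-dione
Product: 2 3,5-dimethyl-1,2-dioxolane-3,5-diol (cis/trans mixture)
Conditions: 30% aq. H2O2 (1.05 equiv), 0 °C → rt; extraction into Et2O, kept as a solution
Reagents that add atoms: hydrogen peroxide, OO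
Why: Perhydrate formation followed by 5-exo closure of the hydroperoxide onto the second carbonyl gives the cyclic bis(peroxyhemiketal), the spontaneous and long-known mode of addition of H2O2 to this 1,3-diketone; no stereocontrol is needed because both ring carbons are re-ionised in step 4.

Step 2
Reactants: 2 3,5-dimethyl-1,2-dioxolane-3,5-diol
Product: 3 3,5-dimethoxy-3,5-dimethyl-1,2-dioxolane (cis/trans mixture)
Conditions: MeOH (solvent), TsOH·H2O (5 mol%), 3 Å molecular sieves, 0 °C → rt; NaHCO3; careful concentration
Reagents that add atoms: methanol, CO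
Why: Acid-catalysed exchange of both peroxyhemiketal hydroxyls for methoxy in excess dry methanol (the peroxyhemiketal-to-peroxyketal conversion used to turn 1,2-dioxolan-3-ols into 3-methoxy-1,2-dioxolanes), with sieves removing water and the ring re-closing from any opened hydroperoxy intermediate.

Step 3
Reactants: 4 3-methylbut-2-enal
Product: 5 trimethyl{[(1E)-3-methylbuta-1,3-dien-1-yl]oxy}silane
Conditions: Me3SiOTf (1.1 equiv), Et3N (1.3 equiv), Et2O, 0 °C → rt; pentane, filtration, distillation
Reagents that add atoms: trimethylsilyl trifluoromethanesulfonate, C[Si](C)(C)OS(=O)(=O)C(F)(F)F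
Why: Soft enolisation: O-silylation of the enal and γ-deprotonation by the amine give the silyl dienol ether (either γ-methyl leads to the same diene), whose C1=C2 geometry is of no consequence because that bond becomes the C8–C9 single bond of the enal in step 4.

Step 4
Reactants: 3 3,5-dimethoxy-3,5-dimethyl-1,2-dioxolane, 6 tert-butyl[(1-methoxyethenyl)oxy]dimethylsilane (commercial), 5 trimethyl{[(1E)-3-methylbuta-1,3-dien-1-yl]oxy}silane
Product: 8 rac-methyl 2-[(3S,5R)-3,5-dimethyl-5-[(2E)-2-methyl-4-oxobut-2-en-1-yl]-1,2-dioxolan-3-yl]acetate, via monosubstituted peroxyketal 7 (not isolated)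
Conditions: 3 (1.0 equiv), Me3SiOTf (0.2 equiv), CH2Cl2, −78 °C, 6 (1.0 equiv) added over 1 h; then 5 (1.5 equiv), Me3SiOTf (0.3 equiv), −78 → −40 °C; KH2PO4/K2HPO4 buffer (pH 7); chromatography on SiO2 (trans-arm (E)-isomer collected)
Reagents that add atoms: none
Why: Proposed new method: Me3SiOTf removes one methoxy group of 3 to give a peroxycarbenium ion that ketene acetal 6 traps at C3 (bond C2–C3), the released silyl triflate carrying the chain; the remaining peroxyketal of 7 then ionises in the same way and diene 5 attacks through its unhindered terminal CH2 (bond C5–C6), the silyloxocarbenium ion collapsing to the conjugated enal, (E) from the s-trans diene. The closest known reactions are the Lewis acid-mediated substitution of 3-alkoxy-1,2-dioxolanes by silyl ketene acetals, silyl enol ethers and allylsilanes and the γ-selective vinylogous Mukaiyama addition of 1-siloxydienes to acetals; what is new is running two such substitutions on one bis(peroxyketal) in one flask and using a dienol ether as partner of a peroxycarbenium ion. No ring is closed: the dioxolane of 3 is carried through intact, exocyclic C–OMe ionisation being the productive pathway and any ring-opened cation being able to re-close. C3 is formed without facial bias (racemate; the cis/trans mixture of 3 converges because each ketal carbon becomes planar), and C5 is set relative to it when 5 approaches the flat cation anti to the larger CH2CO2Me group on C3, an approach that transient capping of the syn face by the ester carbonyl would reinforce, so the two arms end up trans, (3S*,5R*). The step needs mono- before bis-substitution by 6 (helped by the two equivalent ketal sites of 3, slow addition and low temperature; the ester product is inert, which is why 6 goes in first), γ- rather than α-attack of 5 (secured by the hindered quaternary electrophile) and survival of the product enal (aldehydes are not activated by catalytic silyl triflate at −78 °C as ketals are).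

Step 5
Reactants: 8 rac-methyl 2-[(3S,5R)-3,5-dimethyl-5-[(2E)-2-methyl-4-oxobut-2-en-1-yl]-1,2-dioxolan-3-yl]acetate
Product: 9 methyl 2-[(3S,5R)-3,5-dimethyl-5-[(2S)-2-methyl-4-oxobutyl]-1,2-dioxolan-3-yl]acetate
Conditions: purified ene-reductase (Old Yellow Enzyme family, taken from a small panel as the member that sets C7 of 9 as drawn), NADP+ (cat.), D-glucose (1.5 equiv), glucose dehydrogenase, KH2PO4/K2HPO4 buffer pH 7.0 (no amine buffer), DMSO (5% v/v), 30 °C; extraction; preparative HPLC on SiO2 to part the two diastereomers
Reagents that add atoms: none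
Why: Old Yellow Enzyme-type asymmetric bioreduction of a β-methyl enal, the substrate class of citral: the carbonyl is held by the hydrogen-bond donors of the active site, reduced flavin delivers hydride to one face of C7 and a tyrosine protonates C8 (net anti addition), so the protein and not the remote ring fixes C7 as (S) in this aldehyde, and the two ring enantiomers of 8 emerge as diastereomers that are parted by chromatography.

Step 6
Reactants: 9 methyl 2-[(3S,5R)-3,5-dimethyl-5-[(2S)-2-methyl-4-oxobutyl]-1,2-dioxolan-3-yl]acetate, 10 [2-(1,3-dioxolan-2-yl)ethyl]triphenylphosphonium bromide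
Product: 12 methyl 2-[(3S,5R)-5-[(2R,4Z)-6-(1,3-dioxolan-2-yl)-2-methylhex-4-en-1-yl]-3,5-dimethyl-1,2-dioxolan-3-yl]acetate, via phosphonium ylide 11 (not isolated)
Conditions: 10 (1.3 equiv), NaN(SiMe3)2 (1.25 equiv), THF, 0 °C, 30 min; −78 °C, 9; → 0 °C; aq. NH4Cl
Reagents that add atoms: none
Why: Wittig olefination with a non-stabilised ylide, generated without excess base and met by the aldehyde at −78 °C, joins C9 to the three-carbon unit C10–C12 as the (Z)-alkene (geometry irrelevant, reduced next); dialkyl peroxides with quaternary peroxide carbons tolerate phosphorus ylides, and C7 is not α to the carbonyl and cannot epimerise.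

Step 7
Reactants: 12 methyl 2-[(3S,5R)-5-[(2R,4Z)-6-(1,3-dioxolan-2-yl)-2-methylhex-4-en-1-yl]-3,5-dimethyl-1,2-dioxolan-3-yl]acetate
Product: 13 methyl 2-[(3S,5R)-5-[(2R)-6-(1,3-dioxolan-2-yl)-2-methylhexyl]-3,5-dimethyl-1,2-dioxolan-3-yl]acetate
Conditions: KO2CN=NCO2K (excess, in portions), AcOH (slow addition), CH2Cl2, 0 °C → rt
Reagents that add atoms: none
Why: Diimide, released by protonation and decarboxylation of the azodicarboxylate, transfers two hydrogens to the unpolarised C9=C10 bond in a concerted syn fashion and does not touch the O–O bond, ester or acetal, which is why it is the standard alkene reduction next to peroxides.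

Step 8
Reactants: 13 methyl 2-[(3S,5R)-5-[(2R)-6-(1,3-dioxolan-2-yl)-2-methylhexyl]-3,5-dimethyl-1,2-dioxolan-3-yl]acetate
Product: 14 methyl 2-[(3S,5R)-3,5-dimethyl-5-[(2R)-2-methyl-7-oxoheptyl]-1,2-dioxolan-3-yl]acetate
Conditions: 2 M aq. HCl/THF (1:3), rt
Reagents that add atoms: water, O
Why: Acid-catalysed hydrolysis of the 1,3-dioxolane acetal unveils the C12 aldehyde, the fully substituted dialkyl peroxide and the methyl ester being stable to dilute aqueous acid at room temperature.

Step 9
Reactants: 15 (4E)-5-phenylpent-4-en-1-ol
Product: 16 1-phenyl-5-{[(4E)-5-phenylpent-4-en-1-yl]sulfanyl}-1H-tetrazole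
Conditions: 1-phenyl-1H-tetrazole-5-thiol (1.2 equiv), PPh3 (1.2 equiv), DIAD (1.2 equiv), THF, 0 °C → rt
Reagents that add atoms: 1-phenyl-1H-tetrazole-5-thiol, Sc1nnnn1-c1ccccc1
Why: Mitsunobu thioetherification: the acidic tetrazolethiol displaces the activated primary alcohol (SN2 on the alkoxyphosphonium ion) without touching the styrenyl alkene.

Step 10
Reactants: 16 1-phenyl-5-{[(4E)-5-phenylpent-4-en-1-yl]sulfanyl}-1H-tetrazole
Product: 17 1-phenyl-5-{[(4E)-5-phenylpent-4-en-1-yl]sulfonyl}-1H-tetrazole
Conditions: (NH4)6Mo7O24·4H2O (10 mol%), 30% aq. H2O2 (6 equiv), EtOH, 0 °C → rt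
Reagents that add atoms: hydrogen peroxide, OO
Why: Molybdate-catalysed oxidation with H2O2 converts the sulfide through the sulfoxide into the sulfone and is selective for sulfur over the disubstituted alkene.

Step 11
Reactants: 14 methyl 2-[(3S,5R)-3,5-dimethyl-5-[(2R)-2-methyl-7-oxoheptyl]-1,2-dioxolan-3-yl]acetate, 17 1-phenyl-5-{[(4E)-5-phenylpent-4-en-1-yl]sulfonyl}-1H-tetrazole
Product: 18 methyl 2-[(3S,5R)-3,5-dimethyl-5-[(2R,7E,11E)-2-methyl-12-phenyldodeca-7,11-dien-1-yl]-1,2-dioxolan-3-yl]acetate
Conditions: 17 (1.2 equiv), KN(SiMe3)2 (1.15 equiv), DME, −60 °C, 30 min; then 14 in DME, −60 °C → rt; aq. NH4Cl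
Reagents that add atoms: none
Why: Julia–Kocienski olefination: the premetalated phenyltetrazolyl sulfone adds to the aldehyde, and Smiles rearrangement with loss of SO2 and tetrazololate gives the C12=C13 alkene, (E) being favoured for a potassium counter-ion in DME with unbranched partners; premetalation keeps free amide base away from the β-peroxy ester and the (16E) alkene is carried in unchanged.

Step 12
Reactants: 18 methyl 2-[(3S,5R)-3,5-dimethyl-5-[(2R,7E,11E)-2-methyl-12-phenyldodeca-7,11-dien-1-yl]-1,2-dioxolan-3-yl]acetate
Product: 19 2-[(3S,5R)-3,5-dimethyl-5-[(2R,7E,11E)-2-methyl-12-phenyldodeca-7,11-dien-1-yl]-1,2-dioxolan-3-yl]acetic acid (CNP0204107.3)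
Conditions: LiOH·H2O (3 equiv), THF/H2O (3:1), 0 °C → rt; 1 M aq. HCl to pH 3; extraction
Reagents that add atoms: lithium hydroxide, [Li+].[OH-]
Why: Saponification by hydroxide attack at the ester carbonyl; both peroxide carbons are quaternary, so base-induced Kornblum–DeLaMare fragmentation is impossible, and the carboxylate formed resists enolisation and β-elimination, so acidification gives the target with all three stereocentres untouched.

**Compound list**

1 | pentane-2,4-dione | CC(=O)CC(C)=O | starting material
2 | 3,5-dimethyl-1,2-dioxolane-3,5-diol (cis/trans mixture) | CC1(O)CC(C)(O)OO1 | intermediate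
3 | 3,5-dimethoxy-3,5-dimethyl-1,2-dioxolane (cis/trans mixture) | COC1(C)CC(C)(OC)OO1 | intermediate
4 | 3-methylbut-2-enal | CC(C)=CC=O | starting material
5 | trimethyl{[(1E)-3-methylbuta-1,3-dien-1-yl]oxy}silane | C=C(C)/C=C/O[Si](C)(C)C | intermediate
6 | tert-butyl[(1-methoxyethenyl)oxy]dimethylsilane | C=C(OC)O[Si](C)(C)C(C)(C)C | starting material
7 | methyl 2-(5-methoxy-3,5-dimethyl-1,2-dioxolan-3-yl)acetate (racemic, both diastereomers) | COC(=O)CC1(C)CC(C)(OC)OO1 | intermediate
8 | rac-methyl 2-[(3S,5R)-3,5-dimethyl-5-[(2E)-2-methyl-4-oxobut-2-en-1-yl]-1,2-dioxolan-3-yl]acetate (needed enantiomer drawn) | O=C/C=C(\C)C[C@]1(C)C[C@@](C)(CC(=O)OC)OO1 | intermediate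
9 | methyl 2-[(3S,5R)-3,5-dimethyl-5-[(2S)-2-methyl-4-oxobutyl]-1,2-dioxolan-3-yl]acetate | C[C@H](CC=O)C[C@]1(C)C[C@@](C)(CC(=O)OC)OO1 | intermediate
10 | [2-(1,3-dioxolan-2-yl)ethyl]triphenylphosphonium bromide | [Br-].C1COC(CC[P+](c2ccccc2)(c2ccccc2)c2ccccc2)O1 | starting material
11 | [2-(1,3-dioxolan-2-yl)ethylidene]triphenyl-λ5-phosphane | C1COC(CC=P(c2ccccc2)(c2ccccc2)c2ccccc2)O1 | intermediate
12 | methyl 2-[(3S,5R)-5-[(2R,4Z)-6-(1,3-dioxolan-2-yl)-2-methylhex-4-en-1-yl]-3,5-dimethyl-1,2-dioxolan-3-yl]acetate | C[C@H](C/C=C\CC1OCCO1)C[C@]1(C)C[C@@](C)(CC(=O)OC)OO1 | intermediate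
13 | methyl 2-[(3S,5R)-5-[(2R)-6-(1,3-dioxolan-2-yl)-2-methylhexyl]-3,5-dimethyl-1,2-dioxolan-3-yl]acetate | C[C@H](CCCCC1OCCO1)C[C@]1(C)C[C@@](C)(CC(=O)OC)OO1 | intermediate
14 | methyl 2-[(3S,5R)-3,5-dimethyl-5-[(2R)-2-methyl-7-oxoheptyl]-1,2-dioxolan-3-yl]acetate | C[C@H](CCCCC=O)C[C@]1(C)C[C@@](C)(CC(=O)OC)OO1 | intermediate
15 | (4E)-5-phenylpent-4-en-1-ol | OCCC/C=C/c1ccccc1 | starting material
16 | 1-phenyl-5-{[(4E)-5-phenylpent-4-en-1-yl]sulfanyl}-1H-tetrazole | S(CCC/C=C/c1ccccc1)c1nnnn1-c1ccccc1 | intermediate
17 | 1-phenyl-5-{[(4E)-5-phenylpent-4-en-1-yl]sulfonyl}-1H-tetrazole | O=S(=O)(CCC/C=C/c1ccccc1)c1nnnn1-c1ccccc1 | intermediate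
18 | methyl 2-[(3S,5R)-3,5-dimethyl-5-[(2R,7E,11E)-2-methyl-12-phenyldodeca-7,11-dien-1-yl]-1,2-dioxolan-3-yl]acetate | C[C@H](CCCC/C=C/CC/C=C/c1ccccc1)C[C@]1(C)C[C@@](C)(CC(=O)OC)OO1 | intermediate
19 | 2-[(3S,5R)-3,5-dimethyl-5-[(2R,7E,11E)-2-methyl-12-phenyldodeca-7,11-dien-1-yl]-1,2-dioxolan-3-yl]acetic acid | C[C@H](CCCC/C=C/CC/C=C/c1ccccc1)C[C@]1(C)C[C@@](C)(CC(=O)O)OO1 | target

**Step count.** Total: 12 steps. Longest linear sequence: 9 steps (1, 2, 4, 5, 6, 7, 8, 11, 12) from pentane-2,4-dione.

**Steps most likely to fail**

Step 4 (bears the label). Three processes threaten it. The first substitution may not stop cleanly, so that part of 7 is ionised again and takes up a second acetate arm while part of 3 is left over for the diene. The hindered tertiary peroxycarbenium ion may be captured slowly by the diene, or at its α-carbon, or may fragment by ring opening before capture. The preference for approach anti to the acetate arm may be weak, so that the cis-arm isomer accompanies 8. The fallback uses known reaction types only, sets out from 3 and comes back at 8. An excess of 3 is treated with 6 and Me3SiOTf in CH2Cl2 at −78 °C (the known silyl ketene acetal substitution of an alkoxydioxolane), and monosubstituted peroxyketal 7 is isolated while unreacted 3 is recovered. Compound 7 is then treated with trimethyl(2-methylprop-2-en-1-yl)silane and Me3SiOTf at −78 °C, the known allylsilane substitution, again with approach anti to the acetate arm, to give rac-methyl 2-[(3S,5R)-3,5-dimethyl-5-(2-methylprop-2-en-1-yl)-1,2-dioxolan-3-yl]acetate F1. Cross-metathesis of F1 with (E)-but-2-enal (second-generation Hoveyda–Grubbs catalyst RuCl2(=CH-C6H4-2-OiPr)(H2IMes), CH2Cl2, 40 °C) then gives enal 8.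

Step 5. Turnover may stall because the dioxolane next to C7 fits the active site poorly. Facial control may erode if the enal isomerises from (E) to (Z) in the medium. The O–O bond may be reduced by reduced flavin or by trace metal ions in the enzyme preparation. The two diastereomers may co-elute. The fallback sets out from 8 and comes back at 9, and replaces the enzyme by iminium-ion transfer hydrogenation under counteranion control: morpholinium (S)-3,3'-bis(2,4,6-triisopropylphenyl)-1,1'-binaphthyl-2,2'-diyl phosphate (20 mol%), diethyl 2,6-dimethyl-1,4-dihydropyridine-3,5-dicarboxylate (1.1 equiv), 1,4-dioxane, 50 °C. This reaction type is established for β-methyl-β-alkyl enals such as citral and is convergent in alkene geometry, because the iminium ion equilibrates before hydride transfer. By analogy with the citral case the (S)-phosphate is expected to give the required configuration at C7, which would be checked on the first run. The same chromatographic separation then gives 9. If separation is not practical at the stage of 9, it is moved to 13 or 18. This fallback makes no new compound (F0).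

Step 2. Under acid the ring opens reversibly to hydroperoxy ketone forms, and these can shed hydrogen peroxide, so that the material drains towards enol ether and ketal forms of the diketone instead of the bis(peroxyketal). The fallback sets out from 2 and comes back at 3 and avoids any C–O ionisation: Purdie methylation with MeI and Ag2O in CH2Cl2 at rt in the dark, an O-alkylation used for hydroperoxides and hemiacetal hydroxyls, which leaves the ring bonds untouched. This fallback makes no new compound (F0).

The base-mediated steps 6, 11 and 12 expose a β-peroxy ester to an ylide, a sulfonyl carbanion and hydroxide. These reaction types are routinely run on dialkyl peroxides whose peroxide carbons are quaternary, so they rank below the three steps above.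

Further compounds
F1 | step 4 | rac-methyl 2-[(3S,5R)-3,5-dimethyl-5-(2-methylprop-2-en-1-yl)-1,2-dioxolan-3-yl]acetate (needed enantiomer drawn) | C=C(C)C[C@]1(C)C[C@@](C)(CC(=O)OC)OO1
F0 | step 5 | none | none
F0 | step 2 | none | none
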